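## The problem

Compound 20 is a benzofuran-3(2H)-one: a benzene ring A fused to a five-membered ring B (O1, C2, C3), with a free phenol at C6 and, at C2, a hydroxyl group and a (2E,6E)-farnesyl chain. C2 is the only stereocentre. It is a fully substituted hemiketal carbon (O1, OH, C3, C1') with no neighbouring stereocentre to guide it, so its (R) configuration must come from a chiral reagent or catalyst. The hemiketal is also the most fragile function: once deprotonated it can expel the aryloxide O1 and open ring B to an achiral aryl 1,2-dione, so base must be avoided from the moment C2 carries its oxygen. The chain holds three trisubstituted alkenes, two of fixed E geometry. This rules out strong protic or Lewis acids (cation–olefin cyclisation), electrophilic oxidants such as peracids, dioxiranes or OsO4, and catalytic hydrogenation. The C6 phenol has to travel in masked form and be released last under near-neutral conditions. A short assembly is possible because the ether oxygen O1 (on C7a) and the ketone carbon C3 (on C3a) sit on adjacent carbons of ring A, which is the pattern an aryne leaves after taking up an oxygen nucleophile and then an acyl group. C4, next to C3a, is unsubstituted in 20 and can carry a temporary chlorine to steer that capture, and C2 can carry a temporary ester.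

## Retrosynthesis

**20 from 19.** The O–CH2 bond of a 4-methoxybenzyl (PMB) ether at C6 is cut last. The mask has to survive an organolithium, fluoride and a palladium hydride and then leave without base or strong acid. A silyl ether would fall to CsF, a benzyl ether needs hydrogenolysis and a methyl ether needs a Lewis acid, whereas PMB leaves with DDQ in a buffered two-phase medium. The forward step must leave the triene and the hemiketal alone.

**19 from 17.** The C2–OH bond is cut. Cutting C2–C1' instead would require an enantioselective farnesylation of a 2-oxygenated benzofuranone and would take the chain out of the ring-forming step. Compound 17 has no stereocentre worth protecting, so everything before it can be run racemic. The forward step must deliver oxygen to one face of C2 without ever forming the alkoxide of 19, which opens ring B reversibly and would lose the configuration. This asks for oxidation of the enol under acid catalysis, not of the enolate.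

**17 from 15.** Two auxiliary groups are removed in one operation: the allyl ester at C2 and the chlorine at C4, by way of 16. Both fall to zerovalent palladium and formate, so the two helpers together cost one step. The simplification is only formal (C–C and C–Cl become C–H), but it is what allows the next cut.

**15 from 8 and 12.** This is the key disconnection: O1–C7a and C3–C3a are cut together, leading back to aryne 13 (released from silyl triflate 8) and the tertiary hydroxy malonate 12. The neighbouring cuts (O1–C2 plus C3–C3a by ether formation and Friedel–Crafts acylation, or C2–C3 by Dieckmann closure) need a ring A that already carries oxygen and carboxyl ortho to each other, and they add the chain afterwards. The aryne cut makes both ortho bonds at once and brings C2, C3 and the whole farnesyl chain in one piece from a fragment of similar size. Three things are asked of the forward reaction: oxygen must attack the aryne carbon remote from chlorine, the aryl anion must acylate faster than it is protonated, and the product must not re-enter the reaction. The last point is the reason for the second ester in 12. It makes the hydroxyl acidic enough to be engaged by fluoride, and it makes C2 of 15 quaternary, so that 15 has no acidic C2–H to quench the alkoxide or to be arylated by more aryne. Without it, the ketone 16 would be formed directly under the basic conditions and would be more acidic than the alcohol that makes it.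

**8 from 4, 3 and 1.** The C–Si and O–S bonds of 8 are cut back to the ortho-bromophenol 4 (retro-Brook route to 2-silylaryl triflates). Aryne 13 could equally be generated with silicon and triflate exchanged, but that arrangement needs a 5-chlororesorcinol ether to be functionalised between O and Cl in competition with the position between the two oxygens. With the triflate between chlorine and silicon, the bromine of 4 marks the silicon position without ambiguity. Compound 4 comes from hydroquinone 3 by alkylation of its unhindered oxygen, and 3 from the commercial aldehyde 1 by Dakin oxidation. Compound 1 already has both halogens flanking the phenol.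

**12 from 11, 9 and 10.** The C–OH bond at the malonate carbon is cut (enolate hydroxylation), then the C–C bond to the chain (malonate alkylation with 10). Compared with alkylating a glycolate enolate, the malonate route uses a stabilised enolate twice and keeps both E alkenes of 10 untouched.

## Roads not taken

**Alternative 1:** The cut is at the C2–O and C1'–O bonds of a spiro-epoxide. The (Z)-farnesylidene benzofuranone A1 would be epoxidised at its C2=C1' bond with tert-butyl hydroperoxide and KOH under a cinchona-derived quaternary ammonium salt to give the spiro-oxirane A2. The C1'–O bond would then be reduced and the silyl ether removed.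
- Merits: rings A and B are bought, A1 is one condensation away from commercial material, and nucleophilic epoxidation of enones under phase transfer is a well-tested catalytic asymmetric reaction. The route needs about half the steps of the chosen one, which is a real advantage.
- Weak points: A1 is a cross-conjugated dienone, so the hydroperoxide anion can also add at C3'. The harder problem is the last C–O cleavage. Reductions of α,β-epoxy ketones normally break the Cα–O bond, here C2–O, which is the wrong one. Opening at the allylic C1' through a π-allyl palladium species can move or isomerise the C2'=C3' alkene, and it releases the C2 alkoxide, the very species that opens ring B. Fluoride removal of the silyl ether adds base at the end.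
- Comparison: the chosen plan is longer. Against that it sets a stereocentre formed under acid, with no alkoxide, and no regiochemical question next to the triene.

**Alternative 2:** The cut is at C3a–C7a and C4–C5, so ring A is built. On heating, the terminal ynone of the pyranone ether A3 adds across C3 and C6 of the pyranone, and loss of CO2 from the bridged lactone gives the benzofuranone A4.
- Merits: the tether fixes the substitution pattern of ring A completely, no directing halogen is needed, and the conditions are neutral. In these respects it is better than the chosen plan, which has to add a chlorine and remove it again.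
- Weak points: a benzene ring that can be bought is made de novo. A3 is a 6-alkoxypyran-2-one (a vinylogous anhydride) carrying an α-alkoxy ynone with an acidic C–H, and it would have to survive the high temperature that a three-atom tether requires. A4 is the silyl analogue of 17, so the asymmetric hydroxylation at C2, the hardest step, is not avoided.
- Comparison: both roads meet at the same kind of intermediate. The chosen plan reaches it from two stable fragments of similar size and pays one combined palladium step for its two auxiliary groups.

**Alternative 3:** The cut is at C2–C3. A chiral aminoindanol-derived triazolylidene would convert the aldehyde of the salicylaldehyde ester A5 into an acyl-anion equivalent that adds to the ester carbonyl, closing ring B and giving the hemiketal A6 directly.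
- Merits: this is the most convergent road. One catalytic step forms ring B, the C2–C3 bond and the stereocentre, and no halogen, blocking group or oxidation is needed. If it worked as drawn it would beat the chosen plan clearly on step count.
- Weak points: esters are poor acceptors for carbene-derived acyl anions, and an aryl ester is more likely to transfer its acyl group to the carbene. The tetrahedral adduct is the hemiketal alkoxide, which under the basic conditions can open to the dione, so the selectivity set by the catalyst need not survive. The β,γ-unsaturated acyl group of A5 can drift into conjugation, and the final desilylation is again basic.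
- Comparison: against the brevity, the chosen plan sets bond-forming steps that each have a close tested relative and a C2–O bond formed without the alkoxide.

Key step: step 6

Assumption: the C2 hemiketal of 19 and 20 is taken to hold its configuration in neutral or weakly acidic media at or below room temperature, whereas its alkoxide equilibrates with the achiral ring-opened dione; this is why no base is used after step 8.

Abbreviations: farnesyl = (2E,6E)-3,7,11-trimethyldodeca-2,6,10-trien-1-yl; PMB = 4-methoxybenzyl; TRIP = 3,3'-bis(2,4,6-triisopropylphenyl)-1,1'-binaphthyl-2,2'-diyl hydrogen phosphate; SPhos = 2-dicyclohexylphosphino-2',6'-dimethoxybiphenyl.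

## Route

Step 1
Reactants: 1 3-bromo-5-chloro-4-hydroxybenzaldehyde
Product: 3 2-bromo-6-chlorobenzene-1,4-diol, via aryl formate 2 (not isolated)
Conditions: 30% aq H2O2, NaOH, H2O/THF, 0 °C to rt; aq HCl (under N2)
Reagents that add atoms: hydrogen peroxide, OO
Why: Dakin oxidation: hydroperoxide adds to the aldehyde, the 4-oxidoaryl group migrates to oxygen and formate 2 is saponified in the same pot. The para phenoxide should make aryl migration win despite the two halogens.

Step 2
Reactants: 3 2-bromo-6-chlorobenzene-1,4-diol
Product: 4 2-bromo-6-chloro-4-(4-methoxybenzyloxy)phenol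
Conditions: NaH (2 equiv), degassed DMF, 0 °C; PMBCl (1 equiv), 0 °C to rt; aq NH4Cl
Reagents that add atoms: 4-methoxybenzyl chloride, COc1ccc(CCl)cc1
Why: Williamson etherification of the dianion: the oxide at C4 is the more basic and is unhindered, whereas the oxide at C1 is flanked by Br and Cl and is weakly nucleophilic, so one equivalent of halide should go to O4.

Step 3
Reactants: 4 2-bromo-6-chloro-4-(4-methoxybenzyloxy)phenol
Product: 8 2-chloro-4-(4-methoxybenzyloxy)-6-(trimethylsilyl)phenyl trifluoromethanesulfonate, via aryl trimethylsilyl ether 5 (not isolated), via aryllithium 6 (not isolated), via lithium silylphenoxide 7 (not isolated)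
Conditions: HN(SiMe3)2, THF, 65 °C; evaporate; n-BuLi, THF, −78 °C; Tf2O, −78 °C to rt
Reagents that add atoms: hexamethyldisilazane, C[Si](C)(C)N[Si](C)(C)C; trifluoromethanesulfonic anhydride, O=S(=O)(OS(=O)(=O)C(F)(F)F)C(F)(F)F
Why: O-silylation, Br–Li exchange, 1,3 O-to-C silyl shift (retro-Brook rearrangement) and O-triflation, the standard one-pot route to 2-silylaryl triflates. The lithiated carbon of 6 is meta to chlorine, so no aryne can form at this stage, and exchange at −78 °C is faster than any attack on the PMB ether.

Step 4
Reactants: 9 diallyl malonate; 10 (2E,6E)-farnesyl bromide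
Product: 11 diallyl 2-farnesylmalonate
Conditions: NaH, THF, 0 °C; then 10, 0 °C to rt (9 in excess)
Reagents that add atoms: none
Why: Malonate alkylation by SN2 at the primary allylic bromide, which keeps both E alkenes. Excess malonate suppresses dialkylation.

Step 5
Reactants: 11 diallyl 2-farnesylmalonate
Product: 12 diallyl 2-farnesyl-2-hydroxymalonate
Conditions: KN(SiMe3)2, THF, −78 °C; trans-2-(phenylsulfonyl)-3-phenyloxaziridine, −78 to 0 °C; aq NH4Cl
Reagents that add atoms: trans-2-(phenylsulfonyl)-3-phenyloxaziridine, O=S(=O)(N1OC1c1ccccc1)c1ccccc1
Why: Enolate hydroxylation with an N-sulfonyloxaziridine (Davis oxidation): the potassium enolate attacks the oxaziridine oxygen. The reagent does not epoxidise isolated alkenes at these temperatures.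

Step 6
Reactants: 8 2-chloro-4-(4-methoxybenzyloxy)-6-(trimethylsilyl)phenyl trifluoromethanesulfonate; 12 diallyl 2-farnesyl-2-hydroxymalonate
Product: 15 allyl 4-chloro-2-farnesyl-6-(4-methoxybenzyloxy)-3-oxo-2,3-dihydrobenzofuran-2-carboxylate (racemic), via aryne 13 (not isolated), via aryl anion 14 (not isolated)
Conditions: CsF, THF, 65 °C (12 in slight excess)
Reagents that add atoms: none
Why: Proposed new method: fluoride removes the silyl group of 8 and triflate leaves, giving aryne 13. The tertiary hydroxyl of 12, acidified by its two ester groups and engaged by fluoride, adds through oxygen to the aryne carbon remote from chlorine (the future C7a) and leaves the aryl anion 14 at C3a. Anion 14 attacks one of the two enantiotopic ester carbonyls in a 5-exo-trig addition–elimination that expels allyl oxide and closes ring B, forming O1–C7a and C3–C3a in one operation. The closest known reactions are the capture of arynes by salicylate phenoxides followed by acyl trapping to xanthones and the analogous conversion of α-amino esters into indolin-3-ones; the ring closure itself resembles a Parham cyclisation onto an ester. The step needs regioselectivity, which the chlorine secures: it polarises the aryne so that the nucleophile enters at the distal carbon and the charge develops next to chlorine, the bulk of the tertiary oxygen points the same way, and the weak opposite bias of the para alkoxy group is outweighed. C2 becomes a quaternary stereocentre but is formed racemic and needs no control, since it is erased in step 7. Because C2 of 15 carries no hydrogen, the product can neither quench the alkoxide nor be arylated by further aryne, and THF is used because a C–H acidic solvent could protonate 14 before it acylates.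

Step 7
Reactants: 15 allyl 4-chloro-2-farnesyl-6-(4-methoxybenzyloxy)-3-oxo-2,3-dihydrobenzofuran-2-carboxylate
Product: 17 2-farnesyl-6-(4-methoxybenzyloxy)benzofuran-3(2H)-one (racemic), via chloro ketone 16 (not isolated)
Conditions: Pd(OAc)2 (cat.), SPhos (cat.), Et3N·HCO2H (amine in excess), 1,4-dioxane, rt then 80 °C
Reagents that add atoms: none
Why: Zerovalent palladium ionises the allyl ester, the β-keto carboxylate loses CO2 and formate reduces the allyl fragment to propene (Tsuji deallylation–decarboxylation), giving 16. On warming, the same catalyst inserts into the ketone-activated C4–Cl bond and formate supplies hydride (palladium-catalysed hydrodehalogenation). A homogeneous palladium hydride leaves trisubstituted alkenes and the aryl PMB ether alone, and the excess amine keeps the medium from becoming acidic enough to cyclise the triene.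

Step 8
Reactants: 17 2-farnesyl-6-(4-methoxybenzyloxy)benzofuran-3(2H)-one
Product: 19 (R)-2-farnesyl-2-hydroxy-6-(4-methoxybenzyloxy)benzofuran-3(2H)-one, via aminoxy ketone 18 (not isolated)
Conditions: PhNO (excess), TRIP (cat., its enantiomer chosen for (R)-19), toluene, rt
Reagents that add atoms: nitrosobenzene, O=Nc1ccccc1
Why: Proposed new method: the chiral phosphoric acid enolises 17 to its 3-hydroxybenzofuran form and, holding enol and protonated nitrosobenzene in one hydrogen-bonded assembly, directs O-attack on one face of C2 to give 18, whose N–O bond is then cleaved by a second nitrosobenzene (azoxybenzene leaves), so the neutral hemiketal appears without its alkoxide ever forming. The closest known reaction is the phosphoric-acid-catalysed α-hydroxylation of α-branched cyclic ketones with nitrosobenzene through the enol. C2 is set by the catalyst alone; which face it favours is to be established on the first run.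

Step 9
Reactants: 19 (R)-2-farnesyl-2-hydroxy-6-(4-methoxybenzyloxy)benzofuran-3(2H)-one
Product: 20 (R)-2-farnesyl-2,6-dihydroxybenzofuran-3(2H)-one
Conditions: DDQ, CH2Cl2/aq NaH2PO4–Na2HPO4 (pH 7), 0 °C
Reagents that add atoms: none
Why: Oxidative PMB cleavage: DDQ abstracts hydride from the electron-rich benzylic position and water collapses the cation to the phenol and 4-methoxybenzaldehyde. The buffered two-phase medium stays neutral, so the hemiketal is not deprotonated, and isolated trisubstituted alkenes should not react at 0 °C.

## Compound list

1 | 3-bromo-5-chloro-4-hydroxybenzaldehyde | O=Cc1cc(Br)c(O)c(Cl)c1 | starting material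
2 | 3-bromo-5-chloro-4-hydroxyphenyl formate | O=COc1cc(Br)c(O)c(Cl)c1 | intermediate
3 | 2-bromo-6-chlorobenzene-1,4-diol | Oc1cc(Br)c(O)c(Cl)c1 | intermediate
4 | 2-bromo-6-chloro-4-(4-methoxybenzyloxy)phenol | COc1ccc(COc2cc(Br)c(O)c(Cl)c2)cc1 | intermediate
5 | [2-bromo-6-chloro-4-(4-methoxybenzyloxy)phenoxy]trimethylsilane | C[Si](C)(C)Oc1c(Br)cc(OCc2ccc(OC)cc2)cc1Cl | intermediate
6 | [3-chloro-5-(4-methoxybenzyloxy)-2-(trimethylsilyloxy)phenyl]lithium | [Li]c1cc(OCc2ccc(OC)cc2)cc(Cl)c1O[Si](C)(C)C | intermediate
7 | lithium 2-chloro-4-(4-methoxybenzyloxy)-6-(trimethylsilyl)phenoxide | [Li+].[O-]c1c(Cl)cc(OCc2ccc(OC)cc2)cc1[Si](C)(C)C | intermediate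
8 | 2-chloro-4-(4-methoxybenzyloxy)-6-(trimethylsilyl)phenyl trifluoromethanesulfonate | COc1ccc(COc2cc(Cl)c(OS(=O)(=O)C(F)(F)F)c([Si](C)(C)C)c2)cc1 | intermediate
9 | diallyl malonate (di(prop-2-enyl) propanedioate) | C=CCOC(=O)CC(=O)OCC=C | starting material
10 | (2E,6E)-farnesyl bromide ((2E,6E)-1-bromo-3,7,11-trimethyldodeca-2,6,10-triene) | CC(C)=CCC/C(C)=C/CC/C(C)=C/CBr | starting material
11 | diallyl 2-[(2E,6E)-3,7,11-trimethyldodeca-2,6,10-trien-1-yl]malonate | CC(C)=CCC/C(C)=C/CC/C(C)=C/CC(C(=O)OCC=C)C(=O)OCC=C | intermediate
12 | diallyl 2-hydroxy-2-[(2E,6E)-3,7,11-trimethyldodeca-2,6,10-trien-1-yl]malonate | CC(C)=CCC/C(C)=C/CC/C(C)=C/CC(O)(C(=O)OCC=C)C(=O)OCC=C | intermediate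
13 | 3-chloro-5-(4-methoxybenzyloxy)-1,2-didehydrobenzene (aryne; C1 next to C–H, C2 next to C–Cl) | COc1ccc(COC2=CC#CC(Cl)=C2)cc1 | intermediate
14 | diallyl 2-[2-caesio-3-chloro-5-(4-methoxybenzyloxy)phenoxy]-2-[(2E,6E)-farnesyl]malonate | CC(C)=CCC/C(C)=C/CC/C(C)=C/CC(Oc1cc(OCc2ccc(OC)cc2)cc(Cl)c1[Cs])(C(=O)OCC=C)C(=O)OCC=C | intermediate
15 | allyl 4-chloro-2-[(2E,6E)-farnesyl]-6-(4-methoxybenzyloxy)-3-oxo-2,3-dihydrobenzofuran-2-carboxylate (racemic) | CC(C)=CCC/C(C)=C/CC/C(C)=C/CC1(C(=O)OCC=C)Oc2cc(OCc3ccc(OC)cc3)cc(Cl)c2C1=O | intermediate
16 | 4-chloro-2-[(2E,6E)-farnesyl]-6-(4-methoxybenzyloxy)benzofuran-3(2H)-one (racemic) | CC(C)=CCC/C(C)=C/CC/C(C)=C/CC1Oc2cc(OCc3ccc(OC)cc3)cc(Cl)c2C1=O | intermediate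
17 | 2-[(2E,6E)-farnesyl]-6-(4-methoxybenzyloxy)benzofuran-3(2H)-one (racemic) | CC(C)=CCC/C(C)=C/CC/C(C)=C/CC1Oc2cc(OCc3ccc(OC)cc3)ccc2C1=O | intermediate
18 | (S)-2-[(2E,6E)-farnesyl]-6-(4-methoxybenzyloxy)-2-[(phenylamino)oxy]benzofuran-3(2H)-one (same spatial arrangement at C2 as 19; the descriptor changes because O–N outranks O1) | CC(C)=CCC/C(C)=C/CC/C(C)=C/C[C@@]1(ONc3ccccc3)Oc2cc(OCc4ccc(OC)cc4)ccc2C1=O | intermediate
19 | (R)-2-[(2E,6E)-farnesyl]-2-hydroxy-6-(4-methoxybenzyloxy)benzofuran-3(2H)-one | CC(C)=CCC/C(C)=C/CC/C(C)=C/C[C@@]1(O)Oc2cc(OCc3ccc(OC)cc3)ccc2C1=O | intermediate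
20 | (R)-2-[(2E,6E)-farnesyl]-2,6-dihydroxybenzofuran-3(2H)-one (CNP0212006.1) | CC(C)=CCC/C(C)=C/CC/C(C)=C/C[C@@]1(O)Oc2cc(O)ccc2C1=O | target

## Step count and least certain steps

Total: 9 steps. Longest linear sequence: 7 steps (1 → 3 → 4 → 8 → 15 → 17 → 19 → 20); the chain arm (9 and 10 → 11 → 12) joins at step 6.

**Step 6 (key step).** Most likely to go wrong is proton transfer to aryl anion 14 before it acylates, which would leave a simple aryl ether of 12. Attack at the wrong aryne carbon, loss of chloride from 14, or cleavage of the non-enolisable β-keto ester by allyl oxide late in the reaction are further possibilities. The fallback closes ring B by Dieckmann condensation instead of aryne capture, uses known chemistry throughout, sets out from 10 and returns at 17.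
- Commercial methyl 2,4-dihydroxybenzoate F1 is etherified at its non-chelated hydroxyl (PMBCl, K2CO3, acetone) to methyl 2-hydroxy-4-(4-methoxybenzyloxy)benzoate F2.
- O-Alkylation with methyl bromoacetate (K2CO3, DMF) gives methyl 2-(2-methoxy-2-oxoethoxy)-4-(4-methoxybenzyloxy)benzoate F3.
- NaOMe in MeOH closes ring B to methyl 3-hydroxy-6-(4-methoxybenzyloxy)benzofuran-2-carboxylate F4.
- C-Allylation of F4 with 10 under Pd(PPh3)4 and K2CO3 in THF (Tsuji–Trost conditions, under which any O-farnesyl ether is re-ionised and passed on to carbon) gives methyl 2-farnesyl-6-(4-methoxybenzyloxy)-3-oxo-2,3-dihydrobenzofuran-2-carboxylate F5.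
- Krapcho demethoxycarbonylation (LiCl, wet DMSO, 130 °C) gives 17.

No chlorine is needed on this path, so step 7 falls away with it.

**Step 8.** The facial selectivity may be poor on this flat, long-chain substrate. Nitrogen instead of oxygen attack, slow N–O cleavage of 18, or an ene reaction of nitrosobenzene with the chain alkenes may also interfere. The fallback replaces asymmetric catalysis by resolution, sets out from 17 and returns at 19. The potassium enolate of 17 (KN(SiMe3)2, THF, −78 °C) is oxidised with racemic trans-2-(phenylsulfonyl)-3-phenyloxaziridine and quenched cold with AcOH. This gives racemic 2-farnesyl-2-hydroxy-6-(4-methoxybenzyloxy)benzofuran-3(2H)-one F6. Its enantiomers are separated by preparative chromatography on a polysaccharide chiral stationary phase with a neutral eluent to give 19. The unwanted antipode can be racemised with a trace of Et3N, through the ring-opened dione, and recycled.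

**Step 7.** The enolate released on decarboxylation may be C-allylated by the allyl–palladium fragment instead of being protonated. The C–Cl reduction may also lag at temperatures where palladium hydride begins to move the chain alkenes or the enolisable ketone couples with unreacted aryl chloride. The fallback changes the directing halogen to bromine, so that both auxiliary groups fall under the mild classical deallylation conditions. It sets out from 12 and returns at 17.
- Commercial 2,6-dibromobenzene-1,4-diol F7 is taken through the operations of steps 2 and 3 to 2,6-dibromo-4-(4-methoxybenzyloxy)phenol F8 and then 2-bromo-4-(4-methoxybenzyloxy)-6-(trimethylsilyl)phenyl trifluoromethanesulfonate F9; one equivalent of n-BuLi exchanges one of the two equivalent bromines.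
- Annulation with 12 as in step 6 gives allyl 4-bromo-2-farnesyl-6-(4-methoxybenzyloxy)-3-oxo-2,3-dihydrobenzofuran-2-carboxylate F10.
- Pd(PPh3)4 with Et3N·HCO2H in THF at 40 °C then cleaves the C–Br bond and the allyl ester to give 17.

The price is a bromide that is lost more easily from the aryl anion in the annulation, which is why chlorine is the first choice.

**Step 9.** The configuration at C2 may erode, or DDQ may oxidise the substrate elsewhere, if cleavage of the aryl PMB ether is slow. The fallback uses an allyl ether in place of PMB, so that no oxidant is needed and the stereocentre is created in the very last step. It sets out from 3 and returns at 20.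
- The dianion of 3 is alkylated with allyl bromide to 4-(allyloxy)-2-bromo-6-chlorophenol F11.
- The operations of step 3 give 4-(allyloxy)-2-chloro-6-(trimethylsilyl)phenyl trifluoromethanesulfonate F12.
- Annulation with 12 as in step 6 gives allyl 6-(allyloxy)-4-chloro-2-farnesyl-3-oxo-2,3-dihydrobenzofuran-2-carboxylate F13.
- The palladium/formate conditions of step 7 remove the allyl ether together with the ester and the chlorine, giving 2-farnesyl-6-hydroxybenzofuran-3(2H)-one F14 (racemic).
- The hydroxylation of step 8 then gives 20 directly.

This path is one step shorter. It is held in reserve because it puts a free, acidic phenol into the enantio-determining step, where it competes with the enol for the chiral acid.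

**Step 2.** Alkylation may occur at the hindered oxygen or at both oxygens, and the dianion may be oxidised by air to the quinone. The fallback sets out from 3 and returns at 4 without a new compound. The neutral diol is treated with 4-methoxybenzyl trichloroacetimidate and catalytic camphorsulfonic acid in CH2Cl2 at 0 °C. Under acid it is the neutral hydroxyl groups that compete, and the one at C4 is both the more electron-rich and the unhindered one.

## Further compounds

F1 | step 6 | methyl 2,4-dihydroxybenzoate (commercial) | COC(=O)c1ccc(O)cc1O
F2 | step 6 | methyl 2-hydroxy-4-(4-methoxybenzyloxy)benzoate | COC(=O)c1ccc(OCc2ccc(OC)cc2)cc1O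
F3 | step 6 | methyl 2-(2-methoxy-2-oxoethoxy)-4-(4-methoxybenzyloxy)benzoate | COC(=O)COc1cc(OCc2ccc(OC)cc2)ccc1C(=O)OC
F4 | step 6 | methyl 3-hydroxy-6-(4-methoxybenzyloxy)benzofuran-2-carboxylate | COC(=O)c1oc2cc(OCc3ccc(OC)cc3)ccc2c1O
F5 | step 6 | methyl 2-[(2E,6E)-farnesyl]-6-(4-methoxybenzyloxy)-3-oxo-2,3-dihydrobenzofuran-2-carboxylate (racemic) | CC(C)=CCC/C(C)=C/CC/C(C)=C/CC1(C(=O)OC)Oc2cc(OCc3ccc(OC)cc3)ccc2C1=O
F6 | step 8 | racemic 2-[(2E,6E)-farnesyl]-2-hydroxy-6-(4-methoxybenzyloxy)benzofuran-3(2H)-one | CC(C)=CCC/C(C)=C/CC/C(C)=C/CC1(O)Oc2cc(OCc3ccc(OC)cc3)ccc2C1=O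
F7 | step 7 | 2,6-dibromobenzene-1,4-diol (commercial) | Oc1cc(Br)c(O)c(Br)c1
F8 | step 7 | 2,6-dibromo-4-(4-methoxybenzyloxy)phenol | COc1ccc(COc2cc(Br)c(O)c(Br)c2)cc1
F9 | step 7 | 2-bromo-4-(4-methoxybenzyloxy)-6-(trimethylsilyl)phenyl trifluoromethanesulfonate | COc1ccc(COc2cc(Br)c(OS(=O)(=O)C(F)(F)F)c([Si](C)(C)C)c2)cc1
F10 | step 7 | allyl 4-bromo-2-[(2E,6E)-farnesyl]-6-(4-methoxybenzyloxy)-3-oxo-2,3-dihydrobenzofuran-2-carboxylate (racemic) | CC(C)=CCC/C(C)=C/CC/C(C)=C/CC1(C(=O)OCC=C)Oc2cc(OCc3ccc(OC)cc3)cc(Br)c2C1=O
F11 | step 9 | 4-(allyloxy)-2-bromo-6-chlorophenol | C=CCOc1cc(Br)c(O)c(Cl)c1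
F12 | step 9 | 4-(allyloxy)-2-chloro-6-(trimethylsilyl)phenyl trifluoromethanesulfonate | C=CCOc1cc(Cl)c(OS(=O)(=O)C(F)(F)F)c([Si](C)(C)C)c1
F13 | step 9 | allyl 6-(allyloxy)-4-chloro-2-[(2E,6E)-farnesyl]-3-oxo-2,3-dihydrobenzofuran-2-carboxylate (racemic) | CC(C)=CCC/C(C)=C/CC/C(C)=C/CC1(C(=O)OCC=C)Oc2cc(OCC=C)cc(Cl)c2C1=O
F14 | step 9 | 2-[(2E,6E)-farnesyl]-6-hydroxybenzofuran-3(2H)-one (racemic) | CC(C)=CCC/C(C)=C/CC/C(C)=C/CC1Oc2cc(O)ccc2C1=O
F0 | step 2 | none | none
A1 | alternative 1 | (Z)-2-[(2E,6E)-3,7,11-trimethyldodeca-2,6,10-trien-1-ylidene]-6-(triisopropylsilyloxy)benzofuran-3(2H)-one | CC(C)=CCC/C(C)=C/CC/C(C)=C/C=C1\Oc2cc(O[Si](C(C)C)(C(C)C)C(C)C)ccc2C1=O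
A2 | alternative 1 | spiro-oxirane of the C2=C1' bond of A1, C2 configured as in 20 | CC(C)=CCC/C(C)=C/CC/C(C)=C/[C@@H]3[C@@]1(O3)Oc2cc(O[Si](C(C)C)(C(C)C)C(C)C)ccc2C1=O
A3 | alternative 2 | 6-{[(6E,10E)-7,11,15-trimethyl-3-oxohexadeca-6,10,14-trien-1-yn-4-yl]oxy}-4-(triisopropylsilyloxy)-2H-pyran-2-one | CC(C)=CCC/C(C)=C/CC/C(C)=C/CC(OC1=CC(O[Si](C(C)C)(C(C)C)C(C)C)=CC(=O)O1)C(=O)C#C
A4 | alternative 2 | 2-[(2E,6E)-farnesyl]-6-(triisopropylsilyloxy)benzofuran-3(2H)-one | CC(C)=CCC/C(C)=C/CC/C(C)=C/CC1Oc2cc(O[Si](C(C)C)(C(C)C)C(C)C)ccc2C1=O
A5 | alternative 3 | 2-formyl-5-(triisopropylsilyloxy)phenyl (3E,7E)-4,8,12-trimethyltrideca-3,7,11-trienoate | CC(C)=CCC/C(C)=C/CC/C(C)=C/CC(=O)Oc1cc(O[Si](C(C)C)(C(C)C)C(C)C)ccc1C=O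
A6 | alternative 3 | (R)-2-[(2E,6E)-farnesyl]-2-hydroxy-6-(triisopropylsilyloxy)benzofuran-3(2H)-one | CC(C)=CCC/C(C)=C/CC/C(C)=C/C[C@@]1(O)Oc2cc(O[Si](C(C)C)(C(C)C)C(C)C)ccc2C1=O
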